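**Retrosynthetic overview**
- 21 ⇐ 20 ⇐ 17: the phenol benzyl ethers come off last and C9''H2OH comes from a vinyl group. The threo C7''/C8'' pair comes from an asymmetric (Z)-γ-aryloxyallylboration of aldehyde 13, with the O-allyl group of furofuran 12 as the nucleophile.
- 12 ⇐ monocyclic lactol 10 (key step): ring A (C7–O–C9') and ring B (C7'–O–C9) close in one flask. Ring A forms by stereoconvergent benzylic-cation capture (exo guaiacyl). Ring B forms by a lactol ring switch on the intact C7'–O bond, then ionic reduction (endo syringyl).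
- 10 ⇐ 9 ⇐ lactone 6 + O-benzylvanillin 7: a trans-selective lactone aldol sets C8, and partial reduction leaves C9 at the aldehyde level and C9' at the alcohol level.
- 6 ⇐ O-allylsyringaldehyde 2 + methyl 4-oxobutanoate 3: an (R)-proline anti cross-aldol, reduction and lactonisation set C7' and C8'.
- Ring order: a sacrificial butyrolactone forms in step 2; it is opened and replaced by rings A and B together in step 5.

Assumption: the SMILES is read literally, giving exo guaiacyl (7R,8S), endo syringyl (7'S,8'S) and a threo side chain (7''R,8''R). Lignan numbering is used throughout: C7 benzylic, C8 bridgehead, C9 CH2; primes mark the syringyl half and double primes the side chain.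

**Step 1**
Reactants: 1 syringaldehyde
Product: 2 4-(allyloxy)-3,5-dimethoxybenzaldehyde
Conditions: allyl bromide, K2CO3, DMF, 60 °C
Reagents that add atoms: allyl bromide, C=CCBr
Why: Williamson ether synthesis on the only acidic OH; the allyl group masks the syringyl phenol through steps 2–5 and later supplies the side-chain carbons, and no stereocentre is formed.

**Step 2**
Reactants: 2 4-(allyloxy)-3,5-dimethoxybenzaldehyde; 3 methyl 4-oxobutanoate
Product: 6 (4S)-4-{(S)-[4-(allyloxy)-3,5-dimethoxyphenyl](hydroxy)methyl}dihydrofuran-2(3H)-one, via aldol aldehyde 4 (not isolated), via diol ester 5 (not isolated)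
Conditions: (R)-proline (20 mol %), DMF, 4 °C, slow addition of 3 (1.5 equiv, 24 h); then MeOH, NaBH4, −20 → 0 °C; aq. citric acid
Reagents that add atoms: none
Why: Enamine-catalysed direct cross-aldol in which the (E)-enamine of 3 adds through the hydrogen-bonded chair transition state to one face of the non-enolisable aldehyde 2, giving the anti aldol (C7' S, C8' R in 4, named C8' S in 6 after the priority change), and in-situ NaBH4 reduction of the formyl group triggers lactonisation onto the methyl ester before the aldol can epimerise.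

**Step 3**
Reactants: 6 (4S)-4-{(S)-[4-(allyloxy)-3,5-dimethoxyphenyl](hydroxy)methyl}dihydrofuran-2(3H)-one; 7 4-(benzyloxy)-3-methoxybenzaldehyde
Product: 9 (3R,4S)-4-{(S)-[4-(allyloxy)-3,5-dimethoxyphenyl](hydroxy)methyl}-3-{[4-(benzyloxy)-3-methoxyphenyl](hydroxy)methyl}dihydrofuran-2(3H)-one (C7 carbinol epimers), via dilithio enolate 8 (not isolated)
Conditions: LiN(i-Pr)2 (2.3 equiv), THF, −78 °C, 1 h; 7 (1.2 equiv), −78 °C, 1 h; AcOH, −78 °C
Reagents that add atoms: none
Why: Lactone-enolate aldol addition through the alkoxide–enolate dianion, in which the aldehyde approaches anti to the bulky C4 arm and fixes C8 (3,4-trans, the relationship a cis-fused bicycle needs), while carbinol C7 forms as an epimer mixture that is left uncontrolled because step 5 erases it.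

**Step 4**
Reactants: 9 lactone diol
Product: 10 (3R,4S)-4-{(S)-[4-(allyloxy)-3,5-dimethoxyphenyl](hydroxy)methyl}-3-{[4-(benzyloxy)-3-methoxyphenyl](hydroxy)methyl}tetrahydrofuran-2-ol (anomers and C7 epimers)
Conditions: i-Bu2AlH (3.5 equiv), CH2Cl2, −78 °C, 1 h; aq. potassium sodium tartrate
Reagents that add atoms: none
Why: Partial γ-lactone reduction stops at the aluminium hemiacetal at −78 °C, so C9 (aldehyde level) is now chemically distinct from C9' (alcohol level), and no stereocentre of the target is touched.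

**Step 5 (key step)**
Reactants: 10 lactol triol
Product: 12 (1R,3aS,4S,6aS)-4-[4-(allyloxy)-3,5-dimethoxyphenyl]-1-[4-(benzyloxy)-3-methoxyphenyl]tetrahydro-1H,3H-furo[3,4-c]furan, via bicyclic lactol 11 (not isolated)
Conditions: BF3·OEt2 (0.3 equiv), 4 Å molecular sieves, CH2Cl2, −40 °C, 1 h; then Et3SiH (4 equiv), BF3·OEt2 (2 equiv), −78 °C, 1 h; aq. NaHCO3
Reagents that add atoms: none
Why: Proposed new method: substoichiometric BF3·OEt2 ionises only the 4-benzyloxy-3-methoxybenzylic alcohol (both C7 epimers give the same cation, whereas the 4-alkoxy-3,5-dimethoxybenzylic C7'–OH is a much poorer cation precursor because its para oxygen is twisted out of conjugation), the C9' oxygen freed by ring–chain tautomerism of the lactol captures that cation on the convex face to close ring A with the guaiacyl group exo (C7 = R), the C7' hydroxyl re-closes on the C9 aldehyde to form ring B without its C–O bond ever breaking so that the anti-aldol configuration becomes the endo syringyl group (C7' = S), and Et3SiH with more BF3·OEt2 at −78 °C then removes the anomeric OH of 11 through the oxocarbenium ion; the closest known reaction types are the acid-mediated benzylic-cation (quinone-methide-type) etherification used to close furofurans and the Et3SiH/BF3·OEt2 lactol-to-cyclic-ether ionic reduction, which spares acid-labile furofurans at −78 °C.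

**Step 6**
Reactants: 12 O-allyl furofuran; 13 4-(benzyloxy)-3,5-dimethoxybenzaldehyde
Product: 17 (1R,2R)-1-[4-(benzyloxy)-3,5-dimethoxyphenyl]-2-(aryloxy)but-3-en-1-ol in which aryl is the syringyl ring of the furofuran of 12, via allyllithium 14 (not isolated), via allylborane 15 (not isolated), via borinate 16 (not isolated)
Conditions: s-BuLi (1.05 equiv), THF, −78 °C, 30 min; (−)-Ipc2BOMe (1.1 equiv), −78 °C, 1 h; BF3·OEt2 (1.3 equiv), then 13 (1.3 equiv), −78 °C, 4 h; NaOH, 30% H2O2, 0 °C → rt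
Reagents that add atoms: none
Why: Brown (Z)-γ-alkoxyallylboration, in which kinetic α-lithiation of the allyl ether gives the oxygen-chelated (Z)-oxyallyl anion, boron capture and methoxide abstraction give the (Z)-γ-aryloxyallylborane, its chair transition state converts Z geometry into the syn (threo) relationship, and the isopinocampheyl groups derived from (+)-α-pinene select the aldehyde face that gives 7''R,8''R.

**Step 7**
Reactants: 17 homoallylic alcohol
Product: 20 (1R,2R)-1-[4-(benzyloxy)-3,5-dimethoxyphenyl]-2-(aryloxy)propane-1,3-diol (di-O-benzyl target), via ozonide 18 (not isolated), via aldehyde 19 (not isolated)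
Conditions: O3, CH2Cl2, −78 °C (stop at first excess), N2 purge; MeOH, NaBH4, −78 → 0 °C
Reagents that add atoms: ozone, [O-][O+]=O
Why: Ozonolysis with reductive work-up, in which the isolated terminal alkene reacts with O3 much faster than the alkoxyarenes at −78 °C and immediate hydride reduction of the α-aryloxy aldehyde 19 prevents epimerisation at C8'' or retro-aldol, so both side-chain stereocentres are retained.

**Step 8**
Reactants: 20 di-O-benzyl target
Product: 21 target CNP0317965.1
Conditions: H2 (1 atm), 10% Pd/C, EtOAc–EtOH, rt, stop after 2 equiv H2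
Reagents that add atoms: none
Why: Catalytic hydrogenolysis, in which the two aryl benzyl ethers cleave much faster than the benzylic C–O bonds of the furofuran and the secondary benzylic alcohol when uptake is stopped at two equivalents, and no stereocentre is affected.

**Compound list**
1 | syringaldehyde (4-hydroxy-3,5-dimethoxybenzaldehyde) | COc1cc(C=O)cc(OC)c1O | starting material
2 | 4-(allyloxy)-3,5-dimethoxybenzaldehyde | C=CCOc1c(OC)cc(C=O)cc1OC | intermediate
3 | methyl 4-oxobutanoate | COC(=O)CCC=O | starting material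
4 | methyl (3R,4S)-4-[4-(allyloxy)-3,5-dimethoxyphenyl]-3-formyl-4-hydroxybutanoate (anti aldol) | COC(=O)C[C@@H](C=O)[C@H](O)c1cc(OC)c(OCC=C)c(OC)c1 | intermediate
5 | methyl (3S,4S)-4-[4-(allyloxy)-3,5-dimethoxyphenyl]-4-hydroxy-3-(hydroxymethyl)butanoate | COC(=O)C[C@@H](CO)[C@H](O)c1cc(OC)c(OCC=C)c(OC)c1 | intermediate
6 | (4S)-4-{(S)-[4-(allyloxy)-3,5-dimethoxyphenyl](hydroxy)methyl}dihydrofuran-2(3H)-one | O=C1C[C@H]([C@H](O)c2cc(OC)c(OCC=C)c(OC)c2)CO1 | intermediate
7 | 4-(benzyloxy)-3-methoxybenzaldehyde (O-benzylvanillin) | COc1cc(C=O)ccc1OCc1ccccc1 | starting material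
8 | dilithio alkoxide–enolate of 6 | [Li]OC1=C[C@H]([C@H](O[Li])c2cc(OC)c(OCC=C)c(OC)c2)CO1 | intermediate
9 | (3R,4S)-3,4-trans lactone diol, (S) at C7', C7 epimer mixture | O=C1[C@@H](C(O)c2ccc(OCc3ccccc3)c(OC)c2)[C@H]([C@H](O)c2cc(OC)c(OCC=C)c(OC)c2)CO1 | intermediate
10 | lactol of 9 (anomers, C7 epimers) | OC1[C@@H](C(O)c2ccc(OCc3ccccc3)c(OC)c2)[C@H]([C@H](O)c2cc(OC)c(OCC=C)c(OC)c2)CO1 | intermediate
11 | 9-hydroxy derivative of 12 (bicyclic lactol, anomers; exo guaiacyl, endo syringyl) | COc1cc([C@@H]2OC[C@@H]3[C@H]2C(O)O[C@@H]3c2cc(OC)c(OCC=C)c(OC)c2)ccc1OCc1ccccc1 | intermediate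
12 | (1R,3aS,4S,6aS)-4-[4-(allyloxy)-3,5-dimethoxyphenyl]-1-[4-(benzyloxy)-3-methoxyphenyl]tetrahydro-1H,3H-furo[3,4-c]furan | COc1cc([C@@H]2OC[C@@H]3[C@H]2CO[C@@H]3c2cc(OC)c(OCC=C)c(OC)c2)ccc1OCc1ccccc1 | intermediate
13 | 4-(benzyloxy)-3,5-dimethoxybenzaldehyde | COc1cc(C=O)cc(OC)c1OCc1ccccc1 | starting material
14 | (Z)-3-(aryloxy)allyllithium derived from 12 | COc1cc([C@@H]2OC[C@@H]3[C@H]2CO[C@@H]3c2cc(OC)c(O/C=C\C[Li])c(OC)c2)ccc1OCc1ccccc1 | intermediate
15 | B-[(Z)-3-(aryloxy)allyl]bis(isopinocampheyl)borane (Ipc from (+)-α-pinene) | COc1cc([C@@H]2OC[C@@H]3[C@H]2CO[C@@H]3c2cc(OC)c(O/C=C\CB([C@@H]3C[C@@H]4C[C@H]([C@H]3C)C4(C)C)[C@@H]3C[C@@H]4C[C@H]([C@H]3C)C4(C)C)c(OC)c2)ccc1OCc1ccccc1 | intermediate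
16 | bis(isopinocampheyl)borinate of 17 | COc1cc([C@@H]2OC[C@@H]3[C@H]2CO[C@@H]3c2cc(OC)c(O[C@H](C=C)[C@H](OB([C@@H]3C[C@@H]4C[C@H]([C@H]3C)C4(C)C)[C@@H]3C[C@@H]4C[C@H]([C@H]3C)C4(C)C)c3cc(OC)c(OCc4ccccc4)c(OC)c3)c(OC)c2)ccc1OCc1ccccc1 | intermediate
17 | threo-(7''R,8''R) homoallylic alcohol (vinyl at C8'') | COc1cc([C@@H]2OC[C@@H]3[C@H]2CO[C@@H]3c2cc(OC)c(O[C@H](C=C)[C@H](O)c3cc(OC)c(OCc4ccccc4)c(OC)c3)c(OC)c2)ccc1OCc1ccccc1 | intermediate
18 | 1,2,4-trioxolane (ozonide) of 17 | COc1cc([C@@H]2OC[C@@H]3[C@H]2CO[C@@H]3c2cc(OC)c(O[C@H](C3OCOO3)[C@H](O)c3cc(OC)c(OCc4ccccc4)c(OC)c3)c(OC)c2)ccc1OCc1ccccc1 | intermediate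
19 | α-aryloxy-β-hydroxy aldehyde | COc1cc([C@@H]2OC[C@@H]3[C@H]2CO[C@@H]3c2cc(OC)c(O[C@H](C=O)[C@H](O)c3cc(OC)c(OCc4ccccc4)c(OC)c3)c(OC)c2)ccc1OCc1ccccc1 | intermediate
20 | di-O-benzyl ether of the target | COc1cc([C@@H]2OC[C@@H]3[C@H]2CO[C@@H]3c2cc(OC)c(O[C@H](CO)[C@H](O)c3cc(OC)c(OCc4ccccc4)c(OC)c3)c(OC)c2)ccc1OCc1ccccc1 | intermediate
21 | 4-[(1R,3aS,4S,6aS)-4-(4-{[(1R,2R)-1,3-dihydroxy-1-(4-hydroxy-3,5-dimethoxyphenyl)propan-2-yl]oxy}-3,5-dimethoxyphenyl)tetrahydro-1H,3H-furo[3,4-c]furan-1-yl]-2-methoxyphenol | COc1cc([C@@H]2OC[C@@H]3[C@H]2CO[C@@H]3c2cc(OC)c(O[C@H](CO)[C@H](O)c3cc(OC)c(O)c(OC)c3)c(OC)c2)ccc1O | target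

**Totals**
Total step count: 8. Longest linear sequence: 8 (1 → 2 → 6 → 9 → 10 → 12 → 17 → 20 → 21).

**Three steps most likely to fail**

Step 5.
- Risks:
  - premature reduction of the original lactol ring to a 3,4-disubstituted tetrahydrofuran;
  - E1 loss from the C7 cation to an enal or a furan;
  - Friedel–Crafts closure onto the syringyl ring (aryltetralin);
  - enolisation at C8;
  - slow ionisation at C7'.
- Fallback: do the ring switch one oxidation level higher, where no enolisable aldehyde exists. It sets out from 9. Catalytic camphorsulfonic acid in CH2Cl2 drives translactonisation onto the C7' hydroxyl. The freed C9' hydroxyl then captures the C7 cation to give the endo,exo-furofuranone F1. i-Bu2AlH at −78 °C converts it to 11, now isolated, where the route is rejoined. Et3SiH/BF3·OEt2 at −78 °C then gives 12.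

Step 6.
- Risks:
  - s-BuLi may also lithiate the furofuran benzylic C–H bonds, the OCH2Ph group or ring positions;
  - the aryloxyallyl anion may lose phenoxide or rearrange.
- Fallback: replace the allylboration by an auxiliary-controlled glycolate aldol. It sets out from 12. Pd(PPh3)4 and morpholine in THF remove the allyl group to give the free syringyl phenol F2. K2CO3 and (S)-4-benzyl-3-(chloroacetyl)-1,3-oxazolidin-2-one in acetone give the aryloxyacetyl imide F3. n-Bu2BOTf/Et3N followed by 13 gives the syn glycolate aldol F4 (2S,3R). LiBH4 in THF–MeOH reduces off the auxiliary and delivers 20, where the route is rejoined, so steps 6 and 7 are both bypassed.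

Step 2.
- Risks:
  - the electron-rich aldehyde 2 is a sluggish acceptor;
  - self-aldol of 3 competes;
  - the anti:syn ratio may erode.
- Fallback: replace organocatalysis by an auxiliary-controlled anti aldol. It sets out from 2. (S)-4-Benzyl-1,3-oxazolidin-2-one is acylated (n-BuLi, methyl 4-chloro-4-oxobutanoate) to the succinyl imide F5. MgCl2 (10 mol %), Et3N and Me3SiCl in EtOAc with 2 give the O-silylated anti aldol F6 (2R,3S). NaBH4 in THF–H2O cleaves the imide reductively and the new primary alcohol lactonises onto the methyl ester. Dilute acid removes the silyl group to give 6, where the route is rejoined.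

**Further compounds**
F1 | step 5 | (3S,3aS,6R,6aR)-3-[4-(allyloxy)-3,5-dimethoxyphenyl]-6-[4-(benzyloxy)-3-methoxyphenyl]tetrahydro-1H,3H-furo[3,4-c]furan-1-one (endo,exo-furofuranone) | COc1cc([C@@H]2OC[C@@H]3[C@H]2C(=O)O[C@@H]3c2cc(OC)c(OCC=C)c(OC)c2)ccc1OCc1ccccc1
F2 | step 6 | free syringyl phenol (de-allylated 12) | COc1cc([C@@H]2OC[C@@H]3[C@H]2CO[C@@H]3c2cc(OC)c(O)c(OC)c2)ccc1OCc1ccccc1
F3 | step 6 | aryloxyacetyl imide of (S)-4-benzyl-1,3-oxazolidin-2-one | COc1cc([C@@H]2OC[C@@H]3[C@H]2CO[C@@H]3c2cc(OC)c(OCC(=O)N3[C@@H](Cc4ccccc4)COC3=O)c(OC)c2)ccc1OCc1ccccc1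
F4 | step 6 | syn glycolate aldol (2S,3R) | COc1cc([C@@H]2OC[C@@H]3[C@H]2CO[C@@H]3c2cc(OC)c(O[C@H](C(=O)N3[C@@H](Cc4ccccc4)COC3=O)[C@H](O)c3cc(OC)c(OCc4ccccc4)c(OC)c3)c(OC)c2)ccc1OCc1ccccc1
F5 | step 2 | (S)-4-benzyl-3-(4-methoxy-4-oxobutanoyl)-1,3-oxazolidin-2-one (succinyl imide) | COC(=O)CCC(=O)N1[C@@H](Cc2ccccc2)COC1=O
F6 | step 2 | O-silylated anti aldol (2R,3S) | COC(=O)C[C@H]([C@H](O[Si](C)(C)C)c1cc(OC)c(OCC=C)c(OC)c1)C(=O)N1[C@@H](Cc2ccccc2)COC1=O
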